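**The ceiling.** 2% of right-handed product is what the south-east run reads at 4.00 h, and that is one scatter, 2 percentage points; at 6.00 h the north and south-east runs read 1% and 0%. So these readings can't measure this product, but they give a rough cap, and a rough cap gives you a quick number.

the same everywhere: left-handed substrate 0.071 M; right-handed substrate 0.071 M; solid reagent 0.177 M
- north: racemization catalyst 4 mM; run made earlier
- south-east: racemization catalyst 6 mM; run made earlier
- amber: racemization catalyst 3.5 mM; time 8.0 h
- ochre: racemization catalyst 5.0 mM; time 8.0 h

- north (time / h: left-handed product / %, right-handed product / %): 0.417: 1, 1; 0.667: 0, 2; 1.00: 2, 0; 1.50: 2, 0; 2.50: 9, 0; 4.00: 16, 0; 6.00: 23, 1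
- south-east (time / h: left-handed product / %, right-handed product / %): 0.833: 0, 0; 1.50: 3, 0; 2.50: 5, 1; 3.00: 7, 2; 4.00: 16, 2; 5.00: 16, 0; 6.00: 22, 0

(each reading ± 2 percentage points)

- coupling partner is single-handed; left-handed substrate and right-handed substrate are mirror images of each other, charged as a racemate, each of them at the stated concentration
- given per volume of solution although it is solid: solid reagent
- the numbers in the tables scatter by 2 percentage points (one standard deviation)
- at the start none of the solid reagent is in solution
- an excess is the difference of the two amounts in percent of their sum
- an excess is below zero if the other one leads
- the handed part of coupling partner does not stay in what it makes, so the products of the two hands are mirror images too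

1. which one finishes higher in excess of left-handed product over right-handed product in the product ("neither" within 2 percentage points) (amber / ochre / neither)
2. excess of left-handed product over right-handed product in the product at the end, amber
3. excess of left-handed product over right-handed product in the product at the end, ochre

**My reckoning.** I work in powers of ten. Left-handed product averages 22.5% at 6.00 h, so against that cap the hand index is 1.05 or above. The hand index is the base-ten logarithm of left-handed product over right-handed product, which is the logarithm of the selectivity factor while the two substrates stand about equal. My floor in excess is therefore 83.7%. The north and south-east runs, at 4 mM and 6 mM of racemization catalyst, read 23% and 22% of left-handed product, so I give amber and ochre the same floor.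

**Your forecast.** It says 94% for amber, 95% for ochre and neither for which finishes higher, holding that “Racemization therefore looks non-limiting”. We agree on the tie, but we differ on the number: 94% is an index of 1.51, higher than my floor, which is a rough limit from one scattered reading and not an estimate.

**The result.** Amber ends at 98.8% and ochre at 98.9%, so the answer is neither; amber's index is 2.22, above the floor of 1.05.

    coupling partner + left-handed substrate → left-handed product (k = 0.00180 L mol⁻¹ s⁻¹)
    coupling partner + right-handed substrate → right-handed product (k = 1.00 × 10⁻⁵ L mol⁻¹ s⁻¹)
    left-handed substrate + racemization catalyst ⇌ right-handed substrate + racemization catalyst, rate k3*[racemization catalyst]*[left-handed substrate] forward; the back reaction follows from the equilibrium constant (k = 0.0680 L mol⁻¹ s⁻¹)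
    solid reagent ⇌ coupling partner, rate k4*(cs4 - [coupling partner]) while solid is left; crystals form when [coupling partner] > cs4 (solubility = 24.0 mM, k = 1.90 × 10⁻⁴ s⁻¹)

**Parting them.** The forecast's tie would fail if amber and ochre differed by more than 2 points, yet with the step between the two substrates struck out, amber still gives 98.5%. Ochre left until 20 h holds 63.5% of left-handed product against 0.368% of right-handed product, a hand index of 2.24.

(Readings and results were generated by integration on assumed constants; scatter was added.)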